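**Plan**
- The target is an achiral tridepside. Retrosynthesis cuts the ester between rings B and A at both bonds of its carbonyl carbon (C1 of ring B–C(=O) and C(=O)–O4 of ring A), then the ester between rings C and B at its acyl–oxygen bond.
- Enabling feature: that carbonyl sits on C1 of ring B, between the C2 methoxy and C6 methyl groups and para to the C4 oxygen. In the ring B phenol, C1 is the only ring carbon that bears hydrogen, so iodine can be placed there without isomers and exchanged for CO on palladium.
- Forward: the ring B iodophenol is built from 2,5-dimethylresorcinol; the ring C acid and the ring A phenol both come from methyl 2,4-dihydroxy-3,6-dimethylbenzoate.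
- Ring C is esterified onto the iodophenol, the aryl iodide, CO and the ring A phenol are joined in one palladium-catalysed step, and hydrogenolysis followed by acidolysis frees the phenols and the acid.
- No ring is formed and no stereocentre has to be set.

Key step: step 13

Remark: the target has no stereogenic element; carbon monoxide is counted as a commercial starting material and numbered.

**Route**

Step 1
Reactants: 1 2,5-dimethylbenzene-1,3-diol
Product: 3 2,4-dihydroxy-3,6-dimethylbenzaldehyde, via aryl iminium chloride 2 (not isolated)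
Conditions: POCl3 (1.2 equiv), DMF (3 equiv), MeCN, 0 °C to rt; then H2O, 50 °C
Reagents that add atoms: N,N-dimethylformamide, CN(C)C=O; water, O
Why: Vilsmeier–Haack formylation, in which the two ring CH positions of 1 are equivalent (each ortho to one hydroxyl and para to the other), so one aldehyde should form and the iminium salt 2 resists a second attack.

Step 2
Reactants: 3 2,4-dihydroxy-3,6-dimethylbenzaldehyde
Product: 4 2-hydroxy-4-methoxy-3,6-dimethylbenzaldehyde
Conditions: MeI (1.1 equiv), K2CO3 (1.1 equiv), acetone, rt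
Reagents that add atoms: iodomethane, CI
Why: Williamson ether synthesis, selective for the more acidic hydroxyl para to the aldehyde because the ortho hydroxyl is tied up in a hydrogen bond to the carbonyl group.

Step 3
Reactants: 4 2-hydroxy-4-methoxy-3,6-dimethylbenzaldehyde
Product: 6 3-methoxy-2,5,6-trimethylphenol, via benzylic alcohol 5 (not isolated)
Conditions: H2 (3 bar), 10% Pd/C, AcOH, rt
Reagents that add atoms: none
Why: Catalytic hydrogenation of the aldehyde followed by benzylic hydrogenolysis of the electron-rich ortho-hydroxybenzyl alcohol 5 should turn CHO into CH3 without touching the aryl ether or the ring.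

Step 4
Reactants: 6 3-methoxy-2,5,6-trimethylphenol
Product: 7 4-iodo-3-methoxy-2,5,6-trimethylphenol
Conditions: N-iodosuccinimide (1.05 equiv), TsOH·H2O (10 mol %), MeCN, 0 °C, dark
Reagents that add atoms: N-iodosuccinimide, O=C1CCC(=O)N1I
Why: Electrophilic aromatic iodination, regiochemically fixed because the single ring hydrogen of 6 lies para to the hydroxyl and ortho to the methoxy group.

Step 5
Reactants: 8 methyl 2,4-dihydroxy-3,6-dimethylbenzoate
Product: 9 methyl 2,4-bis(benzyloxy)-3,6-dimethylbenzoate
Conditions: BnBr (2.5 equiv), K2CO3 (3 equiv), DMF, 60 °C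
Reagents that add atoms: benzyl bromide, BrCc1ccccc1
Why: Exhaustive Williamson etherification, where excess halide and warm DMF overcome the hydrogen bond that slows alkylation of the hydroxyl next to the ester.

Step 6
Reactants: 9 methyl 2,4-bis(benzyloxy)-3,6-dimethylbenzoate
Product: 10 2,4-bis(benzyloxy)-3,6-dimethylbenzoic acid
Conditions: KOH (5 equiv), DMSO/H2O 4:1, 100 °C; then aq HCl
Reagents that add atoms: potassium hydroxide, [K+].[OH-]
Why: Saponification, in which poorly solvated hydroxide in aqueous DMSO should hydrolyse the doubly ortho-substituted methyl ester while the benzyl ethers stay inert to base.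

Step 7
Reactants: 10 2,4-bis(benzyloxy)-3,6-dimethylbenzoic acid; 7 4-iodo-3-methoxy-2,5,6-trimethylphenol
Product: 12 4-iodo-3-methoxy-2,5,6-trimethylphenyl 2,4-bis(benzyloxy)-3,6-dimethylbenzoate, via mixed trifluoroacetic anhydride 11 (not isolated)
Conditions: (CF3CO)2O (3 equiv), toluene, 0 °C to rt (acid and anhydride premixed, then 7 added)
Reagents that add atoms: none
Why: Trifluoroacetic anhydride-mediated esterification, in which the mixed anhydride of the flanked, electron-rich acid ionises to a slim acylium ion that should acylate even the doubly ortho-methylated phenol on oxygen, C-acylation being excluded because 7 has no ring hydrogen.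

Step 8
Reactants: 8 methyl 2,4-dihydroxy-3,6-dimethylbenzoate
Product: 13 methyl 4-(benzyloxy)-2-hydroxy-3,6-dimethylbenzoate
Conditions: BnBr (1.05 equiv), K2CO3 (1.1 equiv), acetone, reflux
Reagents that add atoms: benzyl bromide, BrCc1ccccc1
Why: Williamson etherification with one equivalent of halide, selective for O4 because the O2 hydroxyl is chelated to the ester carbonyl and crowded by the ester and the C3 methyl group.

Step 9
Reactants: 13 methyl 4-(benzyloxy)-2-hydroxy-3,6-dimethylbenzoate
Product: 14 methyl 4-(benzyloxy)-2-methoxy-3,6-dimethylbenzoate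
Conditions: MeI (3 equiv), K2CO3 (3 equiv), DMF, 60 °C
Reagents that add atoms: iodomethane, CI
Why: Williamson etherification of the remaining chelated phenol, which the small electrophile in warm DMF should alkylate completely.

Step 10
Reactants: 14 methyl 4-(benzyloxy)-2-methoxy-3,6-dimethylbenzoate
Product: 15 4-(benzyloxy)-2-methoxy-3,6-dimethylbenzoic acid
Conditions: KOH (5 equiv), DMSO/H2O 4:1, 100 °C; then aq HCl
Reagents that add atoms: potassium hydroxide, [K+].[OH-]
Why: Saponification of a hindered methyl benzoate under the same forcing conditions as in step 6, with both ethers stable to hydroxide.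

Step 11
Reactants: 15 4-(benzyloxy)-2-methoxy-3,6-dimethylbenzoic acid
Product: 16 tert-butyl 4-(benzyloxy)-2-methoxy-3,6-dimethylbenzoate
Conditions: Me2NCH(OtBu)2 (4 equiv), toluene, 80 °C
Reagents that add atoms: N,N-dimethylformamide di-tert-butyl acetal, CN(C)C(OC(C)(C)C)OC(C)(C)C
Why: Esterification by O-alkylation of the carboxylate with the tert-butyl donor released from the amide acetal, which needs no attack at the flanked carbonyl carbon and installs an ester that is inert to amine base and to zerovalent palladium.

Step 12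
Reactants: 16 tert-butyl 4-(benzyloxy)-2-methoxy-3,6-dimethylbenzoate
Product: 17 tert-butyl 4-hydroxy-2-methoxy-3,6-dimethylbenzoate
Conditions: H2 (1 atm), 10% Pd/C, EtOAc, rt
Reagents that add atoms: none
Why: Hydrogenolysis of the benzyl aryl ether, which should free the C4 phenol and leave the tert-butyl ester and the methyl ether intact.

Step 13
Reactants: 12 4-iodo-3-methoxy-2,5,6-trimethylphenyl 2,4-bis(benzyloxy)-3,6-dimethylbenzoate; 18 carbon monoxide; 17 tert-butyl 4-hydroxy-2-methoxy-3,6-dimethylbenzoate (1.5 equiv)
Product: 19 tert-butyl 4-[(4-{[2,4-bis(benzyloxy)-3,6-dimethylbenzoyl]oxy}-2-methoxy-3,5,6-trimethylbenzoyl)oxy]-2-methoxy-3,6-dimethylbenzoate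
Conditions: Pd(OAc)2 (5 mol %), Xantphos (7.5 mol %), Et3N (3 equiv), CO (5 bar), toluene, 100 °C
Reagents that add atoms: none
Why: Zerovalent palladium, formed in the flask from Pd(OAc)2, should insert into the carbon–iodine bond of 12; CO then inserts into the crowded aryl–palladium bond to give an aroyl complex of divalent palladium, the phenoxide of 17 takes the place of iodide on the metal, and reductive elimination forms the acyl–oxygen bond and returns zerovalent palladium. The closest known reaction type is the palladium-catalysed aryloxycarbonylation of aryl iodides with CO and phenols, applied here to a doubly ortho-substituted iodide at the demanding end of its scope. No ring is closed and no stereocentre is created. The step needs ester formation to win over direct diaryl ether coupling, hydrodeiodination and transesterification of the esters already present. CO pressure and the wide bite angle of Xantphos favour the aroyl complex, the ester between rings C and B is screened by four ortho substituents, and the tert-butyl ester of 17 does not react with Et3N or zerovalent palladium. The position of the new carbonyl is fixed because the iodine of 12 sits on the only carbon of ring B that could carry it.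

Step 14
Reactants: 19 tert-butyl 4-[(4-{[2,4-bis(benzyloxy)-3,6-dimethylbenzoyl]oxy}-2-methoxy-3,5,6-trimethylbenzoyl)oxy]-2-methoxy-3,6-dimethylbenzoate
Product: 20 tert-butyl 4-({4-[(2,4-dihydroxy-3,6-dimethylbenzoyl)oxy]-2-methoxy-3,5,6-trimethylbenzoyl}oxy)-2-methoxy-3,6-dimethylbenzoate
Conditions: H2 (1 atm), 10% Pd/C, EtOAc/THF, rt
Reagents that add atoms: none
Why: Hydrogenolysis of both benzyl aryl ethers on ring C under neutral conditions, which the two aryl esters and the tert-butyl ester should survive.

Step 15
Reactants: 20 tert-butyl 4-({4-[(2,4-dihydroxy-3,6-dimethylbenzoyl)oxy]-2-methoxy-3,5,6-trimethylbenzoyl}oxy)-2-methoxy-3,6-dimethylbenzoate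
Product: 21 4-({4-[(2,4-dihydroxy-3,6-dimethylbenzoyl)oxy]-2-methoxy-3,5,6-trimethylbenzoyl}oxy)-2-methoxy-3,6-dimethylbenzoic acid (target)
Conditions: CF3CO2H, Et3SiH (3 equiv), CH2Cl2, 0 °C to rt
Reagents that add atoms: none
Why: Acidolysis of the tert-butyl ester by alkyl–oxygen cleavage, with Et3SiH reducing the tert-butyl cation before it can alkylate the phenolic rings and with the flanked aryl esters stable to anhydrous acid.

**Compound list**
1 | 2,5-dimethylbenzene-1,3-diol | Cc1cc(O)c(C)c(O)c1 | starting material
2 | N-[(2,4-dihydroxy-3,6-dimethylphenyl)methylidene]-N-methylmethanaminium chloride | C[N+](C)=Cc1c(C)cc(O)c(C)c1O.[Cl-] | intermediate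
3 | 2,4-dihydroxy-3,6-dimethylbenzaldehyde | O=Cc1c(C)cc(O)c(C)c1O | intermediate
4 | 2-hydroxy-4-methoxy-3,6-dimethylbenzaldehyde | COc1cc(C)c(C=O)c(O)c1C | intermediate
5 | 2-(hydroxymethyl)-5-methoxy-3,6-dimethylphenol | COc1cc(C)c(CO)c(O)c1C | intermediate
6 | 3-methoxy-2,5,6-trimethylphenol | COc1cc(C)c(C)c(O)c1C | intermediate
7 | 4-iodo-3-methoxy-2,5,6-trimethylphenol | COc1c(I)c(C)c(C)c(O)c1C | intermediate
8 | methyl 2,4-dihydroxy-3,6-dimethylbenzoate | COC(=O)c1c(C)cc(O)c(C)c1O | starting material
9 | methyl 2,4-bis(benzyloxy)-3,6-dimethylbenzoate | COC(=O)c1c(C)cc(OCc2ccccc2)c(C)c1OCc1ccccc1 | intermediate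
10 | 2,4-bis(benzyloxy)-3,6-dimethylbenzoic acid | OC(=O)c1c(C)cc(OCc2ccccc2)c(C)c1OCc1ccccc1 | intermediate
11 | 2,4-bis(benzyloxy)-3,6-dimethylbenzoic trifluoroacetic anhydride | O=C(OC(=O)C(F)(F)F)c1c(C)cc(OCc2ccccc2)c(C)c1OCc1ccccc1 | intermediate
12 | 4-iodo-3-methoxy-2,5,6-trimethylphenyl 2,4-bis(benzyloxy)-3,6-dimethylbenzoate | COc1c(I)c(C)c(C)c(OC(=O)c2c(C)cc(OCc3ccccc3)c(C)c2OCc2ccccc2)c1C | intermediate
13 | methyl 4-(benzyloxy)-2-hydroxy-3,6-dimethylbenzoate | COC(=O)c1c(C)cc(OCc2ccccc2)c(C)c1O | intermediate
14 | methyl 4-(benzyloxy)-2-methoxy-3,6-dimethylbenzoate | COC(=O)c1c(C)cc(OCc2ccccc2)c(C)c1OC | intermediate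
15 | 4-(benzyloxy)-2-methoxy-3,6-dimethylbenzoic acid | COc1c(C)c(OCc2ccccc2)cc(C)c1C(=O)O | intermediate
16 | tert-butyl 4-(benzyloxy)-2-methoxy-3,6-dimethylbenzoate | COc1c(C)c(OCc2ccccc2)cc(C)c1C(=O)OC(C)(C)C | intermediate
17 | tert-butyl 4-hydroxy-2-methoxy-3,6-dimethylbenzoate | COc1c(C)c(O)cc(C)c1C(=O)OC(C)(C)C | intermediate
18 | carbon monoxide | [C-]#[O+] | starting material
19 | tert-butyl 4-[(4-{[2,4-bis(benzyloxy)-3,6-dimethylbenzoyl]oxy}-2-methoxy-3,5,6-trimethylbenzoyl)oxy]-2-methoxy-3,6-dimethylbenzoate | COc1c(C)c(OC(=O)c2c(C)c(C)c(OC(=O)c3c(C)cc(OCc4ccccc4)c(C)c3OCc3ccccc3)c(C)c2OC)cc(C)c1C(=O)OC(C)(C)C | intermediate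
20 | tert-butyl 4-({4-[(2,4-dihydroxy-3,6-dimethylbenzoyl)oxy]-2-methoxy-3,5,6-trimethylbenzoyl}oxy)-2-methoxy-3,6-dimethylbenzoate | COc1c(C)c(OC(=O)c2c(C)c(C)c(OC(=O)c3c(C)cc(O)c(C)c3O)c(C)c2OC)cc(C)c1C(=O)OC(C)(C)C | intermediate
21 | 4-({4-[(2,4-dihydroxy-3,6-dimethylbenzoyl)oxy]-2-methoxy-3,5,6-trimethylbenzoyl}oxy)-2-methoxy-3,6-dimethylbenzoic acid | COc1c(C)c(OC(=O)c2c(C)c(C)c(OC(=O)c3c(C)cc(O)c(C)c3O)c(C)c2OC)cc(C)c1C(=O)O | target

**Count**
Total: 15 steps. Longest linear sequence: 8 steps (steps 1–4, 7, 13, 14, 15 from 1; equally steps 8–12, 13, 14, 15 from 8).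

**Steps most likely to fail**

1. Step 13. Capture of the doubly flanked aroyl–palladium intermediate by the phenoxide may be slow, so that hydrodeiodination or decarbonylation with aryl ether formation takes over. Fallback from 12: iodine–magnesium exchange with iPrMgCl·LiCl (THF, −20 °C), which the shielded ester should tolerate, would give the arylmagnesium chloride F1. CO2 and acidic work-up would then give 4-{[2,4-bis(benzyloxy)-3,6-dimethylbenzoyl]oxy}-2-methoxy-3,5,6-trimethylbenzoic acid F2. (COCl)2 with catalytic DMF in CH2Cl2 would convert this into the corresponding benzoyl chloride F3. The sodium phenolate F4, made from 17 with NaH in THF, would be acylated by F3 at reflux, and the route is rejoined at 19.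

2. Step 7. O-acylation between two doubly flanked partners may stay incomplete, or the benzyl ether next to the acylium centre may be lost under the acidic conditions. Fallback from 10: (COCl)2 with catalytic DMF in CH2Cl2 would give 2,4-bis(benzyloxy)-3,6-dimethylbenzoyl chloride F5. Phenol 7 would be deprotonated with NaH in THF to sodium 4-iodo-3-methoxy-2,5,6-trimethylphenolate F6. Acylation of F6 by F5 in THF at reflux, a base-mediated acyl substitution instead of an acylium process, would rejoin the route at 12.

3. Step 3. The reduction may stall at the benzylic alcohol, which under acid can condense with the electron-rich product at its free ring position, or the ring may be over-reduced. Fallback from 4: hydrazine hydrate in diethylene glycol would give the (E)-hydrazone F7. Heating with KOH to 190 °C (Wolff–Kishner reduction) passes through no cationic benzylic species and should return to the route at 6.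

**Further compounds**
F1 | step 13 | (4-{[2,4-bis(benzyloxy)-3,6-dimethylbenzoyl]oxy}-2-methoxy-3,5,6-trimethylphenyl)magnesium chloride | COc1c([Mg]Cl)c(C)c(C)c(OC(=O)c2c(C)cc(OCc3ccccc3)c(C)c2OCc2ccccc2)c1C
F2 | step 13 | 4-{[2,4-bis(benzyloxy)-3,6-dimethylbenzoyl]oxy}-2-methoxy-3,5,6-trimethylbenzoic acid | COc1c(C(=O)O)c(C)c(C)c(OC(=O)c2c(C)cc(OCc3ccccc3)c(C)c2OCc2ccccc2)c1C
F3 | step 13 | 4-{[2,4-bis(benzyloxy)-3,6-dimethylbenzoyl]oxy}-2-methoxy-3,5,6-trimethylbenzoyl chloride | COc1c(C(=O)Cl)c(C)c(C)c(OC(=O)c2c(C)cc(OCc3ccccc3)c(C)c2OCc2ccccc2)c1C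
F4 | step 13 | sodium 4-(tert-butoxycarbonyl)-3-methoxy-2,5-dimethylphenolate | COc1c(C)c([O-])cc(C)c1C(=O)OC(C)(C)C.[Na+]
F5 | step 7 | 2,4-bis(benzyloxy)-3,6-dimethylbenzoyl chloride | O=C(Cl)c1c(C)cc(OCc2ccccc2)c(C)c1OCc1ccccc1
F6 | step 7 | sodium 4-iodo-3-methoxy-2,5,6-trimethylphenolate | COc1c(I)c(C)c(C)c([O-])c1C.[Na+]
F7 | step 3 | (E)-2-(hydrazinylidenemethyl)-5-methoxy-3,6-dimethylphenol | COc1cc(C)c(/C=N/N)c(O)c1C
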